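(The numbers in the tables are calculated for substances that don't exist; noise was put on by code.)

**Late times.** At late times the two earlier runs differ in percent but agree as concentration, so I follow [ring] in M.

| flask | solid substrate | remark | time |
|---|---|---|---|
| gamma | 1.4 M | run made earlier |  |
| zeta | 2.2 M | run made earlier |  |
| flask | 1.0 M |  | 40 min |

- gamma (time / min: ring / %): 10.0: 6.2; 20.0: 14.3; 30.0: 22.6; 40.0: 33.0
- zeta (time / min: ring / %): 10.0: 2.8; 20.0: 9.6; 30.0: 13.8; 40.0: 21.6

(standard deviation of a reading: 1 percentage point)

- amount of ring in percent of the solid substrate charged, at 4.0 min, 12 min, 25 min and 40 min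

- the earlier runs were read with a standard deviation of 1 percentage point
- at the start none of the solid substrate is in solution
- a reading or a percentage of ring counts all its forms, free or not

Between 20.0 min and 40.0 min, gamma gains 0.0131 M min⁻¹ and zeta 0.0132 M min⁻¹, so their mean is 0.0131 M min⁻¹, and I carry this common ring rate, an apparent zero order in the charge, as the rise of [ring] per minute.

**The bracket.** Ring in this flask at 40 min cannot pass the charge itself, and I set gamma's 33.0% as the first floor, because the percent at that time is higher in gamma than in zeta. To tighten the top, I put zeta's last [ring] on this charge, which gives 47.5%. To tighten the floor, I carry zeta's reading at 30.0 min forward 10.0 min at the common rate, which gives 43.5%. The fraction left as not ring thus lies between 52.5% and 56.5%. That floor is a stretch, since gamma ended with 0.938 M not ring, more than this flask's 0.565 M.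

**The forecast.** It gives 2%, 10.5%, 26% and 45%, holding that “ring formation is independent of charge”; its last value stands inside my bracket.

**The flask.** It gives 1.69%, 9.93%, 26.3% and 45.6%, also inside.

    2 starting material → open dimer (k = 0.00140 M⁻¹ s⁻¹)
    starting material → ring (k = 0.00300 s⁻¹)
    solid substrate ⇌ starting material, rate k3*(cs3 - [starting material]) while solid is left; crystals form when [starting material] > cs3 (solubility = 0.810 M, k = 3.10 × 10⁻⁴ s⁻¹)
    crystals ⇌ ring, rate k4*(cs4 - [ring]) while solid is left; crystals form when [ring] > cs4 (solubility = 0.200 M, k = 0.0120 s⁻¹)

**Half the charge.** This flask still holds 44.4% of its charge as solid substrate at 40.0 min, and from 25 min on its ring rises 0.0129 M min⁻¹, close to the common rate. With half the solid substrate, 0.500 M, gamma's reading at 20.0 min plus the common rate reckons 92.6% of that charge, leaving 7.40%. That flask gives 88.0%.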